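Ring C is the foundation: its C6 gem-dimethyl carbon beside the C7 oxygen, the C9 oxygen and the C10 methyl map onto a 1,1-dimethyl oxyallyl cation added across C2/C5 of 3-methylfuran. One (4+3) cycloaddition forms C5–C6 and C8–C9, closes the seven-membered ring and leaves the furan oxygen as a C5–O–C9 bridge. The precursors are simply 3-bromo-3-methylbutan-2-one and 3-methylfuran. Afterwards the bridge is opened to a C5 carbinol, which relays chirality to quaternary C10 (Ireland–Claisen); a C11 carbene then joins C5 (bicyclobutane), and a C4 radical closes ring A on the face away from ring C.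

Key step: step 1

Numbering (target locants): C1 is the ring-A ketone carbon, C2 its CH2, C3 the CH(CH3); C4, C5, C11, C10 are the cyclobutane carbons in ring order (C10 quaternary with methyl, C11 bonded to C1); C6 is CMe2, C7 and C9 carry the esters, C8 lies between them. Ring A is C1–C2–C3–C4–C10–C11, ring B is C4–C5–C11–C10, ring C is C4–C5–C6–C7–C8–C9–C10. "β" is the face of ring C that carries C11, "α" the other.

Remark on the chemistry: the cycloadduct is racemic; 4, 5 and 6 are drawn as the enantiomer that is carried on after the resolution in step 3.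

Remark on the chemistry: a nucleophile that opens the C4–C11 bond of the bicyclobutane must enter at C4 from the ring-C side (inversion), so it could never be bridged to C11; C3 is therefore delivered to C4 from the C11 acyl group through a C4 radical.

Assumption: in step 10 the antipode of the ferrocenyl bisphosphine that places boron on the β face of C9 is picked in a two-ligand test; both antipodes are commercial.

Step 1
Reactants: 1 3-methylfuran; 2 3-bromo-3-methylbutan-2-one
Product: 4 (±)-2,2,6-trimethyl-8-oxabicyclo[3.2.1]oct-6-en-3-one, via oxyallyl cation 3 (not isolated)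
Conditions: Et3N, CF3CH2OH, 0 °C to rt, 1 in excess
Reagents that add atoms: none
Why: Et3N enolises 2 toward its methyl group and the tertiary bromide ionises in the fluoroalcohol to the 1,1-dimethyl oxyallyl cation 3, a three-carbon 2π partner that adds across C2 and C5 of the furan 4π system in a concerted but asynchronous (4+3) cycloaddition. The closest known reaction type is the (4+3) cycloaddition of α-haloketone-derived oxyallyl cations with furans under amine/fluoroalcohol conditions, which gives 8-oxabicyclo[3.2.1]oct-6-en-3-ones. Ring C is closed as a carbocycle by intermolecular annulation, C5–C6 and C8–C9 forming in the same operation while the furan oxygen becomes the one-atom C5–O–C9 bridge. The two new stereocentres, C5 and C9, are bridgeheads whose relative configuration is fixed by the bridge (suprafacial addition to the planar furan); nothing controls the absolute sense, so 4 is racemic. The selectivity that matters is regiochemical: the furan carbon next to the methyl group, the more nucleophilic one, should bond first to the unhindered CH2 terminus of 3, leaving the bulky CMe2 terminus for the unsubstituted furan carbon that becomes C5, and the minor regioisomer is removed by chromatography.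

Step 2
Reactants: 4 (±)-2,2,6-trimethyl-8-oxabicyclo[3.2.1]oct-6-en-3-one
Product: 6 (±)-6-hydroxy-4,7,7-trimethylcyclohepta-2,4-dien-1-one, via trimethylsilyl ether 5 (not isolated)
Conditions: TMSOTf (1.2 equiv), Et3N, CH2Cl2, −78 to 0 °C; then 0.5 M aq HCl, THF, 0 °C
Reagents that add atoms: trimethylsilyl trifluoromethanesulfonate, C[Si](C)(C)OS(=O)(=O)C(F)(F)F (its silyl group is held by 5 only)
Why: Silyl-triflate-mediated ring opening of an 8-oxabicyclo[3.2.1]oct-6-en-3-one (vinylogous β-elimination of E1cB type): the ketone can enolise only toward C8, so only the C9–O bond is cleaved and C5 keeps its configuration, silyl capture of the C5 oxygen avoids a free β-alkoxide that could cleave C5–C6 by retro-aldol reaction, and the C6 gem-dimethyl group rules out aromatisation to a tropone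

Step 3
Reactants: 6 (±)-6-hydroxy-4,7,7-trimethylcyclohepta-2,4-dien-1-one; 7 vinyl acetate
Product: 8 (1R)-3,7,7-trimethyl-6-oxocyclohepta-2,4-dien-1-yl acetate
Conditions: immobilised Candida antarctica lipase B, MTBE, 30 °C, stopped near half conversion; chromatography
Reagents that add atoms: none
Why: Lipase-catalysed kinetic resolution by transesterification: with quaternary C6 as the large and vinylic C4 as the medium substituent the Kazlauskas rule predicts faster acylation of the (R)-carbinol, so the enantiomer needed should be obtained directly as the acetate that step 4 requires, and the unreacted (S)-alcohol is separated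

Step 4
Reactants: 8 (1R)-3,7,7-trimethyl-6-oxocyclohepta-2,4-dien-1-yl acetate
Product: 11 2-[(1S)-1,4,4-trimethyl-5-oxocyclohepta-2,6-dien-1-yl]acetic acid, via silyl ketene acetal 9 (not isolated), via silyl ester 10 (not isolated)
Conditions: LDA added to 8/TMSCl/Et3N, THF, −78 °C, then 45 °C; then 1 M HCl
Reagents that add atoms: chlorotrimethylsilane, C[Si](C)(C)Cl (its silyl group is held by 9 and 10 only)
Why: Ireland–Claisen rearrangement: kinetic deprotonation of the acetate with internal silyl quench gives 9, which rearranges suprafacially ([3,3]) across the C5–C4=C10 allyl unit at a temperature well below that of a 1,5-hydrogen shift that would erase C5, so C10–C11 forms on the ring face that carried the C5 oxygen and the (R)-carbinol configuration is transferred to the quaternary centre C10 while C4=C5 is created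

Step 5
Reactants: 11 2-[(1S)-1,4,4-trimethyl-5-oxocyclohepta-2,6-dien-1-yl]acetic acid; 12 (E)-tributyl(prop-1-en-1-yl)stannane
Product: 14 (E)-1-[(1S)-1,4,4-trimethyl-5-oxocyclohepta-2,6-dien-1-yl]pent-3-en-2-one, via acid chloride 13 (not isolated)
Conditions: (COCl)2, catalytic DMF, CH2Cl2, 0 °C to rt, evaporate; then 12, Pd2(dba)3, P(2-furyl)3, THF, 50 °C
Reagents that add atoms: oxalyl chloride, O=C(Cl)C(=O)Cl (its chlorine is held by 13 only)
Why: Acid chloride formation followed by Stille acyl cross-coupling (palladium-catalysed ketone synthesis from an acid chloride and an alkenylstannane) brings in C2, C3 and the C3 methyl as an (E)-enone without any polar organometallic reagent that would attack the ring-C dienone, no stereocentre is formed and the alkene geometry of 12 is retained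

Step 6
Reactants: 14 (E)-1-[(1S)-1,4,4-trimethyl-5-oxocyclohepta-2,6-dien-1-yl]pent-3-en-2-one
Product: 16 (E)-1-diazo-1-[(1S)-1,4,4-trimethyl-5-oxocyclohepta-2,6-dien-1-yl]pent-3-en-2-one, via trifluoroacetyl diketone 15 (not isolated)
Conditions: LiHMDS, THF, −78 °C; CF3CO2CH2CF3; then MsN3, Et3N, H2O, MeCN, rt
Reagents that add atoms: 2,2,2-trifluoroethyl trifluoroacetate, O=C(OCC(F)(F)F)C(F)(F)F (its trifluoroacetyl group is held by 15 only); methanesulfonyl azide, CS(=O)(=O)N=[N+]=[N-]
Why: Detrifluoroacetylative Regitz diazo transfer: the kinetic cross-conjugated enolate forms at C11, the only α'-position because the ring-C ketone cannot enolise, is activated as the trifluoroacetyl diketone 15 and then exchanges the trifluoroacetyl group for N2 with mesyl azide, leaving C10 untouched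

Step 7
Reactants: 16 (E)-1-diazo-1-[(1S)-1,4,4-trimethyl-5-oxocyclohepta-2,6-dien-1-yl]pent-3-en-2-one
Product: 17 bicyclobutane enone (C11 bonded to C10/C4/C5 and carrying the (E)-but-2-enoyl group)
Conditions: Rh2(OAc)4 (1 mol%), CH2Cl2, rt, slow addition of 16
Reagents that add atoms: none
Why: Intramolecular cyclopropanation of a homoallylic α-diazo carbonyl compound to a bicyclo[1.1.0]butane under dirhodium tetraacetate catalysis: the electrophilic carbenoid at C11 has no β-hydrogen to shift (C10 is quaternary) and should prefer the electron-rich C4=C5 alkene over the enone alkene C8=C9, forming C11–C4 and C11–C5 on the face dictated by the C10 tether, so C4, C5 and C11 are set relative to C10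

Step 8
Reactants: 17 bicyclobutane enone
Product: 18 C4-bromo cyclobutane enone (ring B closed; Br on C4 syn to ring C; but-2-enoyl on C11 anti to ring C)
Conditions: HBr (33% in AcOH, 1.1 equiv), CH2Cl2, −20 °C to rt; then Et3N, 0 °C
Reagents that add atoms: hydrogen bromide, Br
Why: Hydrobromination of an acyl bicyclobutane across its strained central bond (homoconjugate addition): bromide enters at C4 and the enol ketonises at C11, where acid-mediated equilibration favours the acyl group trans to the two ring-C bonds at C5 and C10 (cis only to H and CH3), which is the orientation ring A needs, the C4 configuration is irrelevant because C4 becomes a radical, and Et3N reverses any hydrobromination of the enones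

Step 9
Reactants: 18 C4-bromo cyclobutane enone
Product: 19 tricyclic enedione (rings A B C closed; C1 and C7 ketones; C8=C9)
Conditions: Bu3SnH (syringe pump), AIBN, benzene, 80 °C
Reagents that add atoms: none
Why: Tin hydride mediated 6-endo-trig radical cyclisation (intramolecular Giese addition): the nucleophilic cyclobutyl radical at C4 can be reached by the C11 acyl tether only from the face opposite ring C, attack at the enone β-carbon C3 is favoured electronically and by strain over 5-exo attack at C2, and the (E)-enone should react through the conformer that keeps C2 and the C3 methyl away from the C10 methyl, which places the C3 methyl on the C5 side as in the target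

Step 10
Reactants: 19 tricyclic enedione
Product: 21 C9 β-hydroxy diketone, via pinacol boronate 20 (not isolated)
Conditions: CuCl, NaOtBu, Taniaphos (one antipode), B2pin2, MeOH, THF, rt; then NaBO3·4H2O, THF/H2O, 0 °C to rt
Reagents that add atoms: bis(pinacolato)diboron, CC1(C)OB(OC1(C)C)B1OC(C)(C)C(C)(C)O1 (its boryl group is held by 20 only); sodium perborate, [Na+].[O-]OB=O
Why: Copper-catalysed conjugate borylation of the enone followed by stereoretentive perborate oxidation gives the C9 carbinol chemoselectively, the saturated C1 ketone being inert, and because the two faces of the ring-C enone are nearly equivalent inside the cage the face of boron delivery is imposed by the chiral ligand (reagent control), chosen to put the oxygen on the β face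

Step 11
Reactants: 21 C9 β-hydroxy diketone
Product: 22 C7 α, C9 β diol (1,3-anti) with the C1 ketone intact
Conditions: Me4NBH(OAc)3, MeCN/AcOH, −25 °C
Reagents that add atoms: none
Why: Evans–Saksena reduction: the C9 hydroxyl binds the triacetoxyborohydride and delivers hydride internally to the β face of the C7 carbonyl, which should give the 1,3-anti diol with C7–OH on the α face, while the C1 ketone, which has no neighbouring hydroxyl, is not reduced

Step 12
Reactants: 22 C7 α, C9 β diol; 23 angelic acid
Product: 25 CNP0283599.1 (target), via mixed anhydride 24 (not isolated)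
Conditions: 23 (3 equiv), 2,4,6-Cl3C6H2COCl, Et3N, toluene, rt; then 22, toluene, 80 °C
Reagents that add atoms: 2,4,6-trichlorobenzoyl chloride, O=C(Cl)c1c(Cl)cc(Cl)cc1Cl (its aroyl group is held by 24 only)
Why: Yamaguchi-type acylation of both hindered secondary alcohols with the preformed angelic 2,4,6-trichlorobenzoic mixed anhydride in the absence of a nucleophilic catalyst, conditions that preserve the (Z)-geometry of angelates, and no stereocentre changes

Compound list
1 | 3-methylfuran | Cc1ccoc1 | starting material
2 | 3-bromo-3-methylbutan-2-one | CC(=O)C(C)(C)Br | starting material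
3 | 1,1-dimethyl-2-oxidoallyl cation (oxyallyl zwitterion) | C=C([O-])[C+](C)C | intermediate
4 | 2,2,6-trimethyl-8-oxabicyclo[3.2.1]oct-6-en-3-one, racemate; the (1R,5R) enantiomer is drawn | O=C1C[C@H]2O[C@H](C=C2C)C1(C)C | intermediate
5 | 4,7,7-trimethyl-6-(trimethylsilyloxy)cyclohepta-2,4-dien-1-one, racemate; (6R) drawn | O=C1C=CC(C)=C[C@@H](O[Si](C)(C)C)C1(C)C | intermediate
6 | 6-hydroxy-4,7,7-trimethylcyclohepta-2,4-dien-1-one, racemate; (6R) drawn | O=C1C=CC(C)=C[C@@H](O)C1(C)C | intermediate
7 | vinyl acetate | C=COC(C)=O | starting material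
8 | (1R)-3,7,7-trimethyl-6-oxocyclohepta-2,4-dien-1-yl acetate | O=C1C=CC(C)=C[C@@H](OC(C)=O)C1(C)C | intermediate
9 | (1R)-3,7,7-trimethyl-6-oxocyclohepta-2,4-dien-1-yl 1-(trimethylsilyloxy)ethenyl ether (silyl ketene acetal of 8) | O=C1C=CC(C)=C[C@@H](OC(=C)O[Si](C)(C)C)C1(C)C | intermediate
10 | trimethylsilyl 2-[(1S)-1,4,4-trimethyl-5-oxocyclohepta-2,6-dien-1-yl]acetate | O=C1C=C[C@@](C)(CC(=O)O[Si](C)(C)C)C=CC1(C)C | intermediate
11 | 2-[(1S)-1,4,4-trimethyl-5-oxocyclohepta-2,6-dien-1-yl]acetic acid | O=C1C=C[C@@](C)(CC(=O)O)C=CC1(C)C | intermediate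
12 | (E)-tributyl(prop-1-en-1-yl)stannane | C/C=C/[Sn](CCCC)(CCCC)CCCC | starting material
13 | 2-[(1S)-1,4,4-trimethyl-5-oxocyclohepta-2,6-dien-1-yl]acetyl chloride | O=C1C=C[C@@](C)(CC(=O)Cl)C=CC1(C)C | intermediate
14 | (E)-1-[(1S)-1,4,4-trimethyl-5-oxocyclohepta-2,6-dien-1-yl]pent-3-en-2-one | O=C1C=C[C@@](C)(CC(=O)/C=C/C)C=CC1(C)C | intermediate
15 | (E)-1,1,1-trifluoro-3-(1,4,4-trimethyl-5-oxocyclohepta-2,6-dien-1-yl)hept-5-ene-2,4-dione (C10 as in 14; C11 epimers and enol forms) | O=C1C=C[C@@](C)(C(C(=O)C(F)(F)F)C(=O)/C=C/C)C=CC1(C)C | intermediate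
16 | (E)-1-diazo-1-[(1S)-1,4,4-trimethyl-5-oxocyclohepta-2,6-dien-1-yl]pent-3-en-2-one | O=C1C=C[C@@](C)(C(=[N+]=[N-])C(=O)/C=C/C)C=CC1(C)C | intermediate
17 | bicyclobutane enone: ring C (C7 ketone, C8=C9, C6 gem-dimethyl, C10 methyl) with C11 bonded to C10, C4 and C5 on its β face; C11 carries the (E)-but-2-enoyl group | O=C1C=C[C@]2(C)[C@@H]3[C@@H]([C@]23C(=O)/C=C/C)C1(C)C | intermediate
18 | C4-bromo cyclobutane: ring C bridged from C5 to C10 by C11 (ring B closed); Br on C4 syn to ring C; (E)-but-2-enoyl on C11 anti to ring C | O=C1C=C[C@]2(C)[C@H](Br)[C@@H]([C@H]2C(=O)/C=C/C)C1(C)C | intermediate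
19 | 2,6,6,9-tetramethyltricyclo[5.4.0.0(2,8)]undec-3-ene-5,11-dione (target locants: C1 and C7 ketones, C8=C9; C3 methyl on the C5 side) | O=C1C=C[C@]2(C)[C@@H]3[C@@H]([C@H]2C(=O)C[C@H]3C)C1(C)C | intermediate
20 | C9 pinacol boronate of the C1,C7-diketone (boron on the β face) | O=C1C[C@@H](B2OC(C)(C)C(C)(C)O2)[C@]3(C)[C@@H]4[C@@H]([C@H]3C(=O)C[C@H]4C)C1(C)C | intermediate
21 | 3-hydroxy-2,6,6,9-tetramethyltricyclo[5.4.0.0(2,8)]undecane-5,11-dione (C9–OH β) | O=C1C[C@@H](O)[C@]2(C)[C@@H]3[C@@H]([C@H]2C(=O)C[C@H]3C)C1(C)C | intermediate
22 | 3,5-dihydroxy-2,6,6,9-tetramethyltricyclo[5.4.0.0(2,8)]undecan-11-one (C9–OH β, C7–OH α) | O[C@@H]1C[C@@H](O)[C@]2(C)[C@@H]3[C@@H]([C@H]2C(=O)C[C@H]3C)C1(C)C | intermediate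
23 | angelic acid, (Z)-2-methylbut-2-enoic acid | C/C=C(/C)C(=O)O | starting material
24 | (Z)-2-methylbut-2-enoic 2,4,6-trichlorobenzoic anhydride | C/C=C(/C)C(=O)OC(=O)c1c(Cl)cc(Cl)cc1Cl | intermediate
25 | CNP0283599.1: 2,6,6,9-tetramethyl-11-oxotricyclo[5.4.0.0(2,8)]undecane-3,5-diyl bis[(Z)-2-methylbut-2-enoate] | C/C=C(/C)C(=O)O[C@@H]1C[C@@H](OC(=O)/C(C)=C\C)[C@]2(C)[C@@H]3[C@@H]([C@H]2C(=O)C[C@H]3C)C1(C)C | target

Total step count: 12. Longest linear sequence: 12 steps (1 and 2 to 25); 7, 12 and 23 are purchased.

Steps most likely to fail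

Step 7 (bicyclobutanation). The keto carbenoid may leave the cyclopropanation channel (Wolff rearrangement, shift of a ring vinyl carbon from C10, or addition to the enone alkene) before the strained ring forms. The fallback sets out from 11 and returns at 18: the carbene is carried as an ester carbenoid, the class on which this ring closure is best documented, and the enone is attached afterwards. Acid 11 and tert-butyl 2,2,2-trichloroacetimidate (catalytic BF3·OEt2) give tert-butyl 2-[(1S)-1,4,4-trimethyl-5-oxocyclohepta-2,6-dien-1-yl]acetate F1. LiHMDS and CF3CO2CH2CF3 give the α-trifluoroacetyl ester F2, which MsN3/Et3N converts into the α-diazo ester F3. Rh2(OAc)4 closes the bicyclobutane tert-butyl ester F4. HBr in AcOH opens the central bond and cleaves the ester to the C4-bromo cyclobutanecarboxylic acid F5. (COCl)2 gives the bromo acid chloride F6, which is coupled with 12 as in step 5 and equilibrated at C11 with catalytic HBr in AcOH to reach 18.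

Step 9 (ring A closure). Hydrogen-atom transfer from the tin hydride to the C4 radical may outrun the 6-endo ring closure, so that the bromide is merely reduced. The fallback sets out from 18 and returns at 19: a nickel-catalysed reductive conjugate addition that contains no hydrogen-atom donor (NiCl2(dme), neocuproine, Mn powder, Et3SiCl, DMF, rt, high dilution) joins the C4–Br carbon to the silyl-activated enone at nickel and gives the ring-A triethylsilyl enol ether F7; dilute HCl in THF then releases 19.

Step 10 (C9 oxygenation). Facial selectivity of boron delivery at C9 may be poor, because the cage offers almost no intrinsic bias and the ligand may discriminate weakly on this hindered enone. The fallback sets out from 19 and returns at 21: rhodium-catalysed asymmetric conjugate silyl transfer ([Rh(cod)2]OTf, BINAP antipode chosen as in step 10, Me2PhSi–Bpin, Et3N, dioxane/H2O) gives the C9 dimethylphenylsilyl diketone F8, and Fleming–Tamao oxidation with retention (KBr, AcOOH, NaOAc, AcOH, buffered to spare the ketones) gives 21.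

Further compounds
F1 | step 7 | tert-butyl 2-[(1S)-1,4,4-trimethyl-5-oxocyclohepta-2,6-dien-1-yl]acetate | O=C1C=C[C@@](C)(CC(=O)OC(C)(C)C)C=CC1(C)C
F2 | step 7 | tert-butyl 4,4,4-trifluoro-3-oxo-2-(1,4,4-trimethyl-5-oxocyclohepta-2,6-dien-1-yl)butanoate (C10 as in F1) | O=C1C=C[C@@](C)(C(C(=O)C(F)(F)F)C(=O)OC(C)(C)C)C=CC1(C)C
F3 | step 7 | tert-butyl 2-diazo-2-(1,4,4-trimethyl-5-oxocyclohepta-2,6-dien-1-yl)acetate (C10 as in F1) | O=C1C=C[C@@](C)(C(=[N+]=[N-])C(=O)OC(C)(C)C)C=CC1(C)C
F4 | step 7 | bicyclobutane tert-butyl ester (17 with CO2tBu on C11 in place of the but-2-enoyl group) | O=C1C=C[C@]2(C)[C@@H]3[C@@H]([C@]23C(=O)OC(C)(C)C)C1(C)C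
F5 | step 7 | C4-bromo cyclobutanecarboxylic acid (18 with CO2H on C11) | O=C1C=C[C@]2(C)[C@H](Br)[C@@H]([C@H]2C(=O)O)C1(C)C
F6 | step 7 | C4-bromo cyclobutanecarbonyl chloride (18 with COCl on C11) | O=C1C=C[C@]2(C)[C@H](Br)[C@@H]([C@H]2C(=O)Cl)C1(C)C
F7 | step 9 | ring-A triethylsilyl enol ether of 19 (C1–OSiEt3, C1=C2) | O=C1C=C[C@]2(C)[C@@H]3[C@@H]([C@H]2C(O[Si](CC)(CC)CC)=C[C@H]3C)C1(C)C
F8 | step 10 | C9 β-dimethylphenylsilyl C1,C7-diketone | O=C1C[C@@H]([Si](C)(C)c2ccccc2)[C@]3(C)[C@@H]4[C@@H]([C@H]3C(=O)C[C@H]4C)C1(C)C
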